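**Plan**

1. Cuts (guaiane numbering, C1′ = benzylic carbon): C1′–C4, C1′–aryl and C11–O are cut together in the last step. This leads back to 2,4-diformylphloroglucinol, isovaleraldehyde, water and a C15 vinylcyclopropane (C4=C5 beside a temporary C6–C7–C11 ring).
2. Next, the C1–C5 bond of the hydroazulene is cut and C5–C10 is re-made. The five-membered ring (C1–C5) is the contracted ring A, and the seven-membered ring the expanded ring B, of a 6-6-3 dienone.
3. Enabling feature: ring A is a cross-conjugated dienone C1=C2–C3(=O)–C4(CH3)=C5 hinged on quaternary C10. Light bonds C1 to C5, and the C4 methyl directs cleavage of C5–C10.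
4. Forward order: ring B is bought (dihydrocarvone); ring A by Robinson annulation; cyclopropane by vinylogous 1,3-elimination; photochemical 6-6 to 5-7 change; removal of the helpers C10–OH and C3=O; three-component coupling that also opens the cyclopropane.
5. Stereochemistry: C7 comes from the chiral pool and sets C10 in the annulation. Quaternary C10 sets C1 in the photoreaction. The folded bicycle sets C10–H (hydrogenation) and C4 (β-face attack), and the quinone methide geometry sets C1′.

Key step: step 5

Remark: atom labels stay with the atoms through the rearrangement and β is the face of the C7 substituent; commercial 1 holds both C2 epimers, which converge in step 1, and both C3 epimers of 13 converge in step 9.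

**Route**

Step 1
Reactants: 1 (+)-dihydrocarvone; 2 ethyl vinyl ketone
Product: 4 (−)-10-epi-α-cyperone, via Michael adduct diketone 3 (not isolated)
Conditions: KOH (cat.), EtOH, −10 °C to rt; then reflux
Reagents that add atoms: none
Why: Robinson annulation, in which the thermodynamic enolate of 1 should add to 2 by axial attack on the half-chair that keeps the isopropenyl group equatorial, placing the new chain cis and the C10 methyl trans to the C7 substituent before aldol condensation closes ring A.

Step 2
Reactants: 4 (−)-10-epi-α-cyperone
Product: 5 11-chloro-10-epi-eudesm-4-en-3-one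
Conditions: HCl (g), Et2O, 0 °C
Reagents that add atoms: hydrogen chloride, Cl
Why: Markovnikov hydrochlorination of the electron-rich 1,1-disubstituted alkene through the tertiary C11 cation, with the enone inert and no stereocentre formed.

Step 3
Reactants: 5 11-chloro-10-epi-eudesm-4-en-3-one
Product: 6 10-epimaali-4-en-3-one
Conditions: KOt-Bu, t-BuOH, rt
Reagents that add atoms: none
Why: Vinylogous intramolecular enolate alkylation (1,3-elimination of HCl, 3-exo-tet), in which C6 of the extended dienolate can reach C11 only on the β face where C7 holds it, so the cyclopropane is cis-fused and the enone is kept.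

Step 4
Reactants: 6 10-epimaali-4-en-3-one
Product: 7 10-epimaalia-1,4-dien-3-one
Conditions: DDQ, 1,4-dioxane, reflux
Reagents that add atoms: none
Why: DDQ dehydrogenation of a 4-en-3-one by hydride abstraction from C1 of the 2(3)-enol, which should give the cross-conjugated dienone because the linear 4,6-dienone is blocked by the cyclopropane carbon C6.

Step 5
Reactants: 7 10-epimaalia-1,4-dien-3-one
Product: 9 10β-hydroxy-1βH-aromadendr-4-en-3-one, via cyclopropyl oxyallyl zwitterion 8 (not isolated)
Conditions: hν (medium-pressure mercury lamp, Pyrex filter), 45% aq AcOH, N2, rt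
Reagents that add atoms: water, O
Why: Excitation (n→π*) of the cross-conjugated dienone and intersystem crossing lead to bonding between the two β-carbons C1 and C5, and electron demotion gives zwitterion 8, a bicyclo[3.1.0]hexane in which C10 bridges C1 and C5 beside a C2–C3–C4 oxyallyl cation. Protonation on oxygen and rear-side attack of water at C10 then break the strained C5–C10 bond, so that C10 leaves ring A (six to five atoms, C1–C5) and enters ring B (six to seven atoms), and the enol ketonises to the C3 ketone conjugated with C4=C5. The closest known reaction type is the santonin-type (type A) photorearrangement of 4-methylcyclohexa-2,5-dienones in aqueous acid, known for eudesmane and maaliane dienones. Mode of closure: the five-membered ring closes by the transannular C1–C5 bond (a three-membered-ring closure across ring A in the excited state), whereas the seven-membered ring needs no new bond and arises by cleavage of the bond shared by the new cyclopropane and ring B. C1: because C9 must stay exo on the new cyclopropane, C10 can swing only to the face of its own methyl group (α), which leaves H1 β; C10: inversion by water anti to C5 gives 10β-OH and 10α-methyl. The step needs cleavage of C5–C10 instead of C1–C10 (spiro ketone) or a 1,4-shift (lumiketone), which the C4 methyl (charge at C4) and the protic nucleophilic medium secure, and the C6–C7–C11 cyclopropane is spared because C5, to which it is attached, never carries the charge.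

Step 6
Reactants: 9 10β-hydroxy-1βH-aromadendr-4-en-3-one
Product: 11 1βH-aromadendra-4,10(14)-dien-3-one, via tertiary chlorosulfite 10 (not isolated)
Conditions: SOCl2, pyridine, 0 °C
Reagents that add atoms: none
Why: Dehydration by anti E2 elimination of the chlorosulfite, in which H1 is syn to the leaving group and cannot be lost (no conjugated 1(10)-ene) while the freely rotating C14 methyl should supply the antiperiplanar hydrogen for the exocyclic alkene.

Step 7
Reactants: 11 1βH-aromadendra-4,10(14)-dien-3-one
Product: 12 cyclocolorenone
Conditions: H2 (1 atm), RhCl(PPh3)3 (cat.), toluene–EtOH, rt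
Reagents that add atoms: none
Why: Homogeneous hydrogenation that touches only the unhindered 1,1-disubstituted alkene (tetrasubstituted enone and cyclopropane inert) and should deliver hydrogen from the outer face of the folded seven-membered ring, the face of H1, giving 10β-H and 10α-methyl.

Step 8
Reactants: 12 cyclocolorenone
Product: 13 1βH,10βH-aromadendr-4-en-3α-ol
Conditions: LiAlH4, Et2O, 0 °C; aq NaOH work-up
Reagents that add atoms: none
Why: 1,2-Reduction of the enone (the fully substituted C5 blocks conjugate reduction) with hydride expected from the β face opposite C10, the new C3 centre being erased in step 9.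

Step 9
Reactants: 13 1βH,10βH-aromadendr-4-en-3α-ol
Product: 15 (−)-α-gurjunene, via allylic hydrogen sulfate 14 (not isolated)
Conditions: SO3·pyridine, THF, 0 °C; then LiAlH4, THF, 0 °C to rt
Reagents that add atoms: none
Why: Hydrogenolysis of an allylic alcohol through its sulfate monoester, whose anionic leaving group resists ionisation to the cyclopropyl-stabilised allyl cation, so hydride should displace it directly at secondary C3 (the SN2′ terminus C5 is fully substituted) and leave C4=C5 and the cyclopropane in place.

Step 10
Reactants: 16 phloroglucinol
Product: 18 2,4-diformylphloroglucinol, via bis-iminium dichloride 17 (not isolated)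
Conditions: POCl3 (2.2 equiv), DMF (2.2 equiv), 1,4-dioxane, 0 °C to rt; then ice-water
Reagents that add atoms: N,N-dimethylformamide, CN(C)C=O; water, O
Why: Twofold Vilsmeier–Haack formylation of the very electron-rich arene, stopped at the second stage by the stoichiometry and by the deactivating effect of two iminium groups.

Step 11
Reactants: 15 (−)-α-gurjunene; 18 2,4-diformylphloroglucinol; 19 isovaleraldehyde
Product: 21 target CNP0281883.3, via o-quinone methide 20 (not isolated)
Conditions: ethylenediammonium diacetate (cat.), 1,4-dioxane–H2O 4:1, 70 °C
Reagents that add atoms: water, O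
Why: Proposed new method: Knoevenagel condensation of 18 with 19 gives the strongly electrophilic o-quinone methide 20, whose methide carbon C1′ should be attacked by C4 of the tetrasubstituted alkene of 15, because only this regiochemistry places the charge on C5 as a bisected cyclopropylcarbinyl cation; water then attacks tertiary C11 as C6–C11 breaks (cyclopropylcarbinyl to homoallyl), which fixes C5=C6 and the C11 carbinol and leaves C7 untouched. C4 should form by attack on the convex β face, since C10 and its α-methyl lie under the five-membered ring; C1′ should become (S) because 20 reacts with its isobutyl group outside and its ring over the flat five-membered ring, away from C15 and the gem-dimethyl group. If the phenoxide closes on C5 first, the resulting chroman is a tertiary cyclopropylcarbinyl ether of an acidic phenol and should re-ionise in the warm aqueous medium and drain to 21. Closest known reaction types: three-component hetero-Diels–Alder and Michael reactions of diformylphloroglucinol-derived o-quinone methides with terpene alkenes, and Prins-type additions of carbon electrophiles to 2-carene with homoallylic opening of the cyclopropane.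

**Compound list**

1 | (+)-dihydrocarvone, (2R,5R)-2-methyl-5-(prop-1-en-2-yl)cyclohexan-1-one | C[C@@H]1CC[C@H](CC1=O)C(C)=C | starting material
2 | ethyl vinyl ketone (pent-1-en-3-one) | C=CC(=O)CC | starting material
3 | (2R,5R)-2-methyl-2-(3-oxopentyl)-5-(prop-1-en-2-yl)cyclohexan-1-one | C[C@]1(CCC(=O)CC)CC[C@H](CC1=O)C(C)=C | intermediate
4 | (−)-10-epi-α-cyperone, (4aR,7R)-1,4a-dimethyl-7-(prop-1-en-2-yl)-4,4a,5,6,7,8-hexahydronaphthalen-2(3H)-one (10α-methyl, 7β-isopropenyl) | C[C@@]12CCC(=O)C(C)=C1C[C@@H](CC2)C(C)=C | intermediate
5 | 11-chloro-10-epi-eudesm-4-en-3-one, (4aR,7R)-7-(2-chloropropan-2-yl)-1,4a-dimethyl-4,4a,5,6,7,8-hexahydronaphthalen-2(3H)-one | C[C@@]12CCC(=O)C(C)=C1C[C@@H](CC2)C(C)(C)Cl | intermediate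
6 | 10-epimaali-4-en-3-one (epimaalienone): eudesm-4-en-3-one with a C6–C11 bond; 10α-methyl; CMe2 bridge on the β face (6αH, 7αH) | C[C@@]12CCC(=O)C(C)=C1[C@H]3[C@@H](CC2)C3(C)C | intermediate
7 | 10-epimaalia-1,4-dien-3-one (1,2-didehydro-6) | C[C@@]12C=CC(=O)C(C)=C1[C@H]3[C@@H](CC2)C3(C)C | intermediate
8 | zwitterion: 7 with a C1–C5 bond, C10 bridging C1 and C5 on the α face, C2–C3(O−)–C4 oxyallyl cation | C[C@]12CC[C@@H]3[C@@H](C3(C)C)[C@@]14[C@@H]2[CH+]C([O-])=C4C | intermediate
9 | 10β-hydroxy-1βH-aromadendr-4-en-3-one (5-7-3 tricycle; 10α-methyl; CMe2 bridge β) | C[C@]1(O)CC[C@@H]2[C@@H](C2(C)C)C3=C(C(=O)C[C@H]13)C | intermediate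
10 | chlorosulfite ester of 9 | C[C@]1(OS(=O)Cl)CC[C@@H]2[C@@H](C2(C)C)C3=C(C(=O)C[C@H]13)C | intermediate
11 | 1βH-aromadendra-4,10(14)-dien-3-one | C=C1CC[C@@H]2[C@@H](C2(C)C)C3=C(C(=O)C[C@H]13)C | intermediate
12 | cyclocolorenone, 1βH,10βH-aromadendr-4-en-3-one (10α-methyl) | C[C@@H]1CC[C@@H]2[C@@H](C2(C)C)C3=C(C(=O)C[C@H]13)C | intermediate
13 | 1βH,10βH-aromadendr-4-en-3α-ol | C[C@@H]1CC[C@@H]2[C@@H](C2(C)C)C3=C([C@H](O)C[C@H]13)C | intermediate
14 | hydrogen sulfate ester of 13 | C[C@@H]1CC[C@@H]2[C@@H](C2(C)C)C3=C([C@H](OS(=O)(=O)O)C[C@H]13)C | intermediate
15 | (−)-α-gurjunene, (1aR,4R,4aR,7bS)-1,1,4,7-tetramethyl-1a,2,3,4,4a,5,6,7b-octahydro-1H-cyclopropa[e]azulene | C[C@@H]1CC[C@@H]2[C@@H](C2(C)C)C3=C(CC[C@H]13)C | intermediate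
16 | phloroglucinol (benzene-1,3,5-triol) | Oc1cc(O)cc(O)c1 | starting material
17 | bis(dimethyliminiomethyl)phloroglucinol dichloride | C[N+](C)=Cc1c(O)cc(O)c(C=[N+](C)C)c1O.[Cl-].[Cl-] | intermediate
18 | 2,4-diformylphloroglucinol (2,4,6-trihydroxybenzene-1,3-dicarbaldehyde) | O=Cc1c(O)cc(O)c(C=O)c1O | intermediate
19 | isovaleraldehyde (3-methylbutanal) | CC(C)CC=O | starting material
20 | o-quinone methide: 2,4-dihydroxy-5-(3-methylbutylidene)-6-oxocyclohexa-1,3-diene-1,3-dicarbaldehyde, isobutyl trans to the ring C=O | O=C1/C(=C/CC(C)C)C(O)=C(C=O)C(O)=C1C=O | intermediate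
21 | target, 5-[(1S)-1-[(1R,3aR,4R,7R)-7-(2-hydroxypropan-2-yl)-1,4-dimethyl-1,2,3,3a,4,5,6,7-octahydroazulen-1-yl]-3-methylbutyl]-2,4,6-trihydroxybenzene-1,3-dicarbaldehyde | CC(C)C[C@H](c1c(O)c(C=O)c(O)c(C=O)c1O)[C@@]1(C)CC[C@H]2C1=C[C@H](C(C)(C)O)CC[C@H]2C | target

**Step count and risks**

Total step count: 11. Longest linear sequence: 10 (steps 1–9 and 11).

Most likely to fail:

1. **Step 11 (new method).**
   - What may go wrong: poor facial or orientational selectivity in the C1′–C4 bond formation; collapse of the ion pair on oxygen before water arrives; proton loss next to C11; acid-induced isomerisation of the vinylcyclopropane before it meets the quinone methide.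
   - Fallback with known chemistry, from 15 to 21: 15, 18 and 19 are heated with NaOAc in anhydrous AcOH, so that 20 is trapped in the established inverse-demand hetero-Diels–Alder mode. This gives the chroman cycloadduct F1, which is isolated.
   - This tertiary cyclopropylcarbinyl aryl ether is then solvolysed with dilute HClO4 in aqueous acetone (cyclopropylcarbinyl to homoallyl rearrangement, as in the Julia olefin synthesis). That opens the C6–C11 bond, places water on C11 and gives 21.

2. **Step 9.**
   - What may go wrong: ionisation of the allylic sulfate with opening of the cyclopropane, or hydride delivery with allylic shift of the alkene.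
   - Fallback, from 12 to 15, bypassing 13: thioketalisation with 1,2-ethanedithiol and BF3·OEt2 in CH2Cl2 at −20 °C gives the cyclocolorenone 1,3-dithiolane F2. Desulfurisation with acetone-deactivated Raney Ni in EtOH keeps the alkene at C4=C5 and gives 15.

3. **Step 7.**
   - What may go wrong: hydrogen delivery from the inner face of the seven-membered ring, and sluggish reduction of any endocyclic alkene isomer carried over from step 6.
   - Fallback, from 11 to 12: radical hydrogen-atom-transfer hydrogenation with Mn(dpm)3 (dpm = dipivaloylmethanate), PhSiH3 and t-BuOOH in i-PrOH at rt.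
   - This forms the tertiary C10 radical from either alkene isomer and sets C10 in a separate hydrogen-abstraction event instead of a syn addition on a metal. No compound outside the list is made (F0).

Further compounds
F1 | step 11 | chroman cycloadduct of 15 and 20 (C1′–C4 and O–C5 bonds both on the β face, cyclopropane intact) | CC(C)C[C@@H]1c2c(O)c(C=O)c(O)c(C=O)c2O[C@@]34[C@]1(C)CC[C@@H]3[C@H](C)CC[C@@H]5[C@H]4C5(C)C
F2 | step 9 | cyclocolorenone 1,3-dithiolane (3,3-ethylenedithio-1βH,10βH-aromadendr-4-ene) | C[C@@H]1CC[C@@H]2[C@@H](C2(C)C)C3=C(C4(SCCS4)C[C@H]13)C
F0 | step 7 | none | none
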